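All runs are simulated on assumed constants; the scatter is artificial.

Start from amounts: let y be the target as a share of the substrate charged. The flask holds most target at the moment y stops rising.

| flask | substrate | gas | remark | time |
|---|---|---|---|---|
| autumn | 0.33 M | 37 mM (held) | the very flask that is asked about, followed so far |  |
| spring | 0.22 M | 37 mM (held) | run made earlier |  |
| flask | 0.33 M | 37 mM (held) |  | 2.0 h |

| run | time / min | target / % |
|---|---|---|
| autumn | 1.50 | 3.2 |
| autumn | 3.00 | 12.0 |
| autumn | 5.00 | 26.9 |
| autumn | 6.00 | 30.2 |
| autumn | 8.00 | 41.0 |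
| autumn | 10.0 | 48.4 |
| spring | 8.00 | 49.9 |
| spring | 25.0 | 64.8 |
| spring | 40.0 | 56.7 |
| spring | 60.0 | 47.4 |
| spring | 90.0 | 38.7 |
| spring | 120 | 33.5 |

(scatter of a reading: 1 percentage point)

- when, up to 2.0 h, the flask holds most target
- the amount of target, in percent of the substrate charged, at that time

Begin with the late spring readings. Assume a second-order loss, so that the reciprocal of y climbs straight in time, and draw that line through 60.0 min and 120 min, with slope s and intercept u:

s = 0.0146 min⁻¹, u = 1.23

Test it at 90.0 min: the line gives 39.3 %, the reading 38.7 %. Now assume the slope scales with the charge, and carry it to the autumn flask: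

b = 0.0219 min⁻¹, L(t) = 1/(u + b t)

Call b the loss constant: the rise of the reciprocal of y per unit time, proportional to the charge. L is an estimate of the falling branch and no bound on y: in the spring run the line gives 62.7 % at 25.0 min, and the reading there stands higher, 64.8 %.

First way: extrapolate the autumn climb. It ran at 0.0470 min⁻¹ from 5.00 min to 8.00 min, then at 0.0370 min⁻¹ up to 10.0 min. Continue that fall straight, and the climb stops at 18.2 min, with y at 61.8 %.

Second way: follow the gap g = L − y. It shrinks from 47.5 % to 20.4 % between those times, a time constant of

τ = 5.92 min

At 18.2 min the gap is still 5.06 %. It closes at 0.00856 min⁻¹ while L falls at 0.00820 min⁻¹, nearly equal rates, so the peak stands near 18.2 min.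

The ways agree on the time and part on the height. The straight climb ends higher than L, 61.2 %, so it turns the gap negative at 18.2 min, where the steady shrinking still leaves 5.06 %; judge the straight climb the one that cheats. Commit to 56.1 %.

The forecast says 0.36 h and 60 %, “an envelope estimate, not a fit”. The flask gives 0.323 h and 58.2 %.

    target + by-product → side product (k = 0.00170 M⁻¹ s⁻¹)
    intermediate ⇌ target + by-product (K = 0.820 M, k = 0.0130 s⁻¹)
    gas ⇌ reagent, rate k3*(csat - [reagent]) (kL = 0.0200 s⁻¹)
    substrate + reagent ⇌ intermediate (K = 42.0 M⁻¹, k = 0.130 M⁻¹ s⁻¹)

Run L on to 2.0 h in this flask: it gives 25.9 %, and the flask holds 26.3 %. Now raise the charge to 1.3 M, with the time held. In that neighbour flask b becomes 0.0862 min⁻¹, so the line gives 8.64 % at 2.00 h, and the neighbour flask holds more than that, 12.8 %, after a best of 31.6 %.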